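Reckon in moles of product, and the first chemist prices each at two moles of nucleophile: one enters the step, the other catches the acid set free. The second chemist prices it at one.

| flask | electrophile | nucleophile | remark | time |
|---|---|---|---|---|
| delta | 2 M | 2.3 M | run made earlier |  |
| Wednesday's | 2.0 M | 2.00 M |  | 12 min |
| Saturday's | 2.0 M | 3.00 M |  | 12 min |

delta run (percent of the electrophile charged)

| time / min | electrophile / % | product / % |
|---|---|---|
| 3.00 | 47.8 | 37.4 |
| 6.00 | 32.9 | 45.9 |
| 10.0 | 24.2 | 52.3 |
| 12.0 | 23.6 | 52.3 |

(scatter of a reading: 1 percentage point)

- percent here means electrophile units held: one homo dimer counts as two
- what is said of acid set free includes idle adduct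
- steps that have been proposed: electrophile + nucleophile -> acid set free + product; nucleophile + acid set free <-> protonated nucleophile; 2 electrophile -> homo dimer; electrophile + acid set free <-> idle adduct

- part of the electrophile that has reacted at the end, Wednesday's
- part of the electrophile that has reacted at the end, Saturday's
- what raising the concentration of nucleophile from its lowest to its highest value here does to the part of the electrophile that has reacted (changes below 5 percentage points count as none) (it rises / no change / it falls)

For Saturday's, the first chemist's price gives 75.0 %. This allowance, the nucleophile charged, shared out at two per product, over the electrophile charged, is 50.0 % for Wednesday's, so she expects more electrophile to react on Saturday. For the delta run it is 57.5 %, and the product read there lay flat at 52.3 %.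

The second chemist answers that one per product leaves the delta run with nucleophile over. So she expects the acid to hold the remaining electrophile as idle adduct. The delta run's last reading leaves 23.6 %, so she says 76.4 % reacted for both flasks, no change.

The forecast shares the first chemist's price and direction but not her number, for it counts homo dimer beside product: 73 % for Wednesday's (68 % to 77 %), 83 % for Saturday's (78 % to 89 %), and it rises. Against the second chemist it says “A large idle adduct would spare nucleophile and should not give this stall”.

The flasks give 74.3 % for Wednesday's and 84.3 % for Saturday's: it rises, by 10 percentage points, and that gap stands because of the difference in nucleophile charged.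

    electrophile + nucleophile → acid set free + product (k = 0.00210 /M/s)
    nucleophile + acid set free ⇌ protonated nucleophile, settled at all times (K = 2900 /M)
    2 electrophile → homo dimer (k = 4.40 × 10⁻⁴ /M/s)
    electrophile + acid set free ⇌ idle adduct, settled at all times (K = 0.450 /M)

Wednesday's flask with its nucleophile held at the charge reaches 96.5 % instead of 74.3 %, so the shrinking supply is a part of the stop, while idle adduct, at 0.0253 %, makes no difference. The second chemist's no change does hold around Wednesday's, between 1.51 M and 2.49 M of nucleophile, and Saturday's 3.00 M lies beyond that. Saturday's product reaches 74.6 % by 120 min, against its allowance of 75.0 %. Scaled to the neighbour like Saturday's with 0.75 M of nucleophile, the allowance is 18.8 %, and that flask ends at 18.2 % product, with 62.1 % of its electrophile reacted.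

The data were computed for substances that don't exist, and the scatter is random.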